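Assumption: compounds 1, 3, 6 and 7 are bought, and every intermediate that carries the aryl ketone ketal is handled away from light, because benzil ketals undergo photochemical alpha-cleavage.

## Analysis of the target

Ficucaricone C (18) is an unsymmetrical benzil. Its two carbonyl carbons (Ca next to ring A, Cb next to ring B) join a 2,2-dimethyl-2H-chromene to a 4-(3-methylbut-2-enyloxy)phenyl ring. Ring A is pentasubstituted: C4a and C8a belong to the pyran ring (O1, C2, C3, C4, C4a, C8a), C5 carries OMe, C6 the dicarbonyl chain, C7 a free OH, and C8 the only ring hydrogen. There is no stereocentre; the only geometric element that matters on the way is the cis configuration of the alkene that becomes C3=C4. The sensitive groups are: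

- the 1,2-diketone (alkoxide and hydroxide addition, benzilic rearrangement, light);
- the prenyl aryl ether (acid, heat, hydrogenation, zerovalent palladium);
- the styrene-like C3=C4 bond (acid, hydrogenation);
- the chelated phenol.

The difficulty is regiochemical. Three different oxygen functions (pyran ether at C8a, OMe at C5, OH at C7) must be placed around one benzene ring, with the acyl group exactly between C5 and C7 and the pyran fused in the linear sense. The strategy rests on one feature: C5 and C7 are ortho and C8a is para to the acyl-bearing C6. Each of the three C–O bonds can therefore come from a C–F bond of a 2,4,6-trifluorophenyl ketone, and the para carbon C8a is where the pyran oxygen closes the ring.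

## Retrosynthetic reasoning

**18 to 17 (unmask Cb).** The Cb carbonyl is carried as a dimethyl ketal. A free 1,2-diketone would not survive the alkoxide chemistry on ring A, whereas the ketal leaves Ca as a non-enolisable ketone that still activates the ring. The forward step must open a ketal whose oxocarbenium ion is stabilised by the para-alkoxyphenyl group, under aqueous acid mild enough to spare the prenyl ether and the chromene.

**17 to 16 (free the C7 hydroxyl).** The C7 oxygen is carried as a 2-(trimethylsilyl)ethyl ether. A free phenoxide ortho to the ketone would quench the ketone's acceptor power and stop the last substitution. The group leaves under fluoride, which is orthogonal to the prenyl ether, the ketal and both alkenes.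

**16 to 15 (C5–OMe from C5–F).** The C5–O bond is cut back to a C–F bond. C5 is ortho to the ketone and meta to the ethers at C7 and C8a, so these do not deactivate it by resonance. The forward step is a third fluoride displacement by the smallest oxygen nucleophile at the most hindered position.

**15 to 14 (C7–O from C7–F).** In the difluorochromene 14 the two fluorides are electronically alike (both ortho to the ketone, meta to O1 and to each other). The difference is steric: C7 has a hydrogen neighbour, C5 lies between C4a and the acyl carbon. The first intermolecular nucleophile therefore goes to C7 and must carry the removable group; the methoxy group comes second.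

**14 to 12 (key disconnection, O1–C8a).** Cutting O1–C8a, rather than O1–C2 or C4–C4a, turns the pyran into a four-carbon side chain bearing a tertiary alcohol, attached to the ring by a C–C bond made with standard coupling chemistry. It makes the pyran oxygen the third member of the same C–F to C–O logic. The forward reaction needs a tethered tertiary alkoxide to displace the fluoride para to the ketone in 12, not the one ortho to it. This is possible only because the alkene in 12 is cis.

**12 to 11 (cis alkene from alkyne).** The alkene is taken back to an alkyne. The linear alkyne keeps the hydroxyl away from the ring fluorines during the organolithium step, and semihydrogenation sets the cis geometry just before it is needed.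

**11 to 8 and 5 (C6–Ca bond).** The two ring hydrogens of 8 are equivalent and each lies between two fluorines, so deprotonation gives one aryllithium, 9. Acylation with the N-methoxy-N-methylamide 5 brings in Ca, the masked Cb and ring B in one step. The adduct 10 holds until quench, so no alkoxide is set free next to the newly activated trifluoroarene.

**8 to 6 and 7.** The aryl–alkyne bond is made by palladium/copper-catalysed coupling of the iodide 6 with the alkynol 7. The iodine sits between two fluorines, which fixes the side chain at the future C4a.

**5 to 4, 2, 3 and 1.** The amide 5 comes from the ester 4, which comes from the phenol 2 and prenyl bromide 3. The ketal 2 is made from the keto ester 1 before the prenyl group is attached, so that the allyl ether never meets anhydrous acid.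

## Alternatives that were turned down

**Alternative 1:** Both aryl–carbonyl bonds (C6–Ca and Cb–ring B) are cut, with 1,4-dimethylpiperazine-2,3-dione A2 as a two-carbon dielectrophile. In the forward step 4-(3-methylbut-2-enyloxy)phenyllithium A3 and then 6-lithio-5-methoxy-7-(methoxymethoxy)-2,2-dimethyl-2H-chromene A4 add to the two amide carbonyls. Aqueous acid releases 7-O-methoxymethyl ficucaricone C A1, and no ring is formed.

- For: it is the most convergent plan. The diketone appears late and never meets an alkoxide. From a ready chromene it would need fewer steps than the chosen route; on step count it is stronger.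
- Against: the chromene partner must itself be built with three differentiated oxygens. Annulating a symmetrical methoxyresorcinol can close between the two hydroxyls or between OH and OMe, so the ring-A problem is moved, not solved.
- Against: lithiation must choose C6 (between OMe and the acetal oxygen) over C8 (between the acetal oxygen and O1), and both sites are doubly activated.
- Against: the second addition brings a doubly ortho-substituted aryllithium to a carbonyl next to an already tetrahedral, fully substituted carbon.
- On a par: the final acetal removal needs acid in the presence of the prenyl ether, as the chosen route also does.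
- In place of convergence, the chosen strategy offers positional certainty. Its one ring lithiation is at one of two equivalent hydrogens, and the oxygen pattern follows from the fluorine pattern.

**Alternative 2:** The Cb–ring B bond is made by a 1,2-aryl shift in a chalcone, and the three-carbon bridge is later shortened by one carbon. In the forward step Tl(NO3)3 (trivalent thallium) in methanol with HC(OMe)3 moves the aryl group from the beta to the alpha carbon of a 2'-hydroxychalcone. Acid then closes a pyranone through O7 to give 3-(4-hydroxyphenyl)-5-methoxy-8,8-dimethyl-7,8-dihydro-6H-pyrano[3,2-g]chromen-4-one A5. Oxidative cleavage of the enol ether double bond would later remove the extra carbon and free both the diketone and the C7 hydroxyl.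

- For: it follows the likely biogenesis, the aryl migration is dependable, ring A starts from an acylphloroglucinol, and the temporary pyranone protects O7 and Ca together.
- Against: it needs a stoichiometric toxic heavy-metal oxidant and builds a carbon only to remove it.
- Against: the excision cannot coexist with the C3=C4 bond or the prenyl alkene. That is why A5 has a saturated pyran and a free ring-B phenol. Cleavage, dehydrogenation to the chromene and prenylation must follow, all on a free phenolic diketone.
- Against: the linear or angular sense of the dihydropyran annulation and the choice of which hydroxyl is methylated remain open.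
- Comparison: it is longer and puts the least controlled steps last. The chosen route brings in both alkenes in their final form and removes no skeletal carbon.

**Alternative 3:** The pyran is cut at C3–C4 and O1–C2. In the forward step one formyl group of the symmetrical 4,6-dihydroxy-2-methoxybenzene-1,3-dicarbaldehyde A7 condenses with a catalytic secondary amine and (2-methylprop-1-enyl)boronic acid A8. Loss of the amine gives an ortho-quinone methide, and oxa-6π closure gives 7-hydroxy-5-methoxy-2,2-dimethyl-2H-chromene-6-carbaldehyde A6.

- For: two bonds and the ring form in one catalytic operation. The symmetry of A7 makes the choice of formyl group irrelevant, the chromene is in its final oxidation state, and no fluorine is needed. On ring construction it is more economical than coupling, semihydrogenation and substitution.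
- Against: the second formyl group also has an ortho hydroxyl, so only stoichiometry prevents a second annulation.
- Against: A7 needs its methoxy group between two formyl groups, the most hindered and most strongly hydrogen-bonded position.
- Against: A6 stops at an aldehyde. Cb and ring B must still be attached by an acyl anion equivalent and an oxidation next to a free phenol, at least three more steps, and the diketone is then exposed.
- Comparison: the chosen strategy attaches Ca, masked Cb and ring B in one acylation.

Key step: step 7

## Route

Step 1
Reactants: 1 methyl 2-(4-hydroxyphenyl)-2-oxoacetate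
Product: 2 methyl 2-(4-hydroxyphenyl)-2,2-dimethoxyacetate
Conditions: HC(OMe)3, TsOH·H2O (cat.), MeOH, 60 °C; then Et3N
Reagents that add atoms: trimethyl orthoformate, COC(OC)OC; methanol, CO
Why: Acid-catalysed ketalisation; the ketone is activated by the neighbouring ester and the orthoformate removes the water, so the equilibrium should lie on the ketal side. It is done before prenylation so that the acid-labile allyl ether never meets anhydrous acid.

Step 2
Reactants: 2 methyl 2-(4-hydroxyphenyl)-2,2-dimethoxyacetate; 3 prenyl bromide (1-bromo-3-methylbut-2-ene)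
Product: 4 methyl 2,2-dimethoxy-2-[4-(3-methylbut-2-enyloxy)phenyl]acetate
Conditions: K2CO3, acetone, 50 °C
Reagents that add atoms: none
Why: Williamson ether synthesis; the phenoxide attacks the primary allylic bromide by SN2, and the ketal and ester are inert to carbonate.

Step 3
Reactants: 4 methyl 2,2-dimethoxy-2-[4-(3-methylbut-2-enyloxy)phenyl]acetate
Product: 5 N,2,2-trimethoxy-N-methyl-2-[4-(3-methylbut-2-enyloxy)phenyl]acetamide
Conditions: MeNH(OMe)·HCl, i-PrMgCl, THF, −20 → 0 °C
Reagents that add atoms: N,O-dimethylhydroxylamine hydrochloride, CNOC.Cl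
Why: Weinreb amide formation by aminolysis of the ester with the chloromagnesium amide; the two alpha-methoxy groups raise the electrophilicity of the ester and offset the hindrance of the fully substituted alpha-carbon, and no acid is involved.

Step 4
Reactants: 6 1,3,5-trifluoro-2-iodobenzene; 7 2-methylbut-3-yn-2-ol
Product: 8 2-methyl-4-(2,4,6-trifluorophenyl)but-3-yn-2-ol
Conditions: PdCl2(PPh3)2 (2 mol %), CuI (4 mol %), Et3N, THF, 50 °C
Reagents that add atoms: none
Why: Sonogashira coupling; the electron-poor aryl iodide adds readily to zerovalent palladium, the C–F bonds are inert and the free tertiary alcohol is tolerated.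

Step 5
Reactants: 8 2-methyl-4-(2,4,6-trifluorophenyl)but-3-yn-2-ol; 5 N,2,2-trimethoxy-N-methyl-2-[4-(3-methylbut-2-enyloxy)phenyl]acetamide
Product: 11 1-[2,4,6-trifluoro-3-(3-hydroxy-3-methylbut-1-ynyl)phenyl]-2,2-dimethoxy-2-[4-(3-methylbut-2-enyloxy)phenyl]ethanone, via dilithiated alkynol 9 (not isolated), via tetrahedral lithium adduct 10 (not isolated)
Conditions: LiN(i-Pr)2 (2.1 equiv), THF, −78 °C; then 5, −78 → −60 °C; sat. aq. NH4Cl at −78 °C
Reagents that add atoms: none
Why: The first equivalent of base forms the alkoxide and the second removes one of the two equivalent ring hydrogens, each of which lies between two fluorines (fluorine-directed ortho-lithiation), so only one aryllithium can form. Weinreb ketone synthesis then gives the chelated adduct 10, which should not collapse before the quench, so neither over-addition nor release of an alkoxide next to the activated fluoroarene is expected. The linear alkyne keeps the side-chain alkoxide away from the ring fluorines.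

Step 6
Reactants: 11 1-[2,4,6-trifluoro-3-(3-hydroxy-3-methylbut-1-ynyl)phenyl]-2,2-dimethoxy-2-[4-(3-methylbut-2-enyloxy)phenyl]ethanone
Product: 12 1-{2,4,6-trifluoro-3-[(Z)-3-hydroxy-3-methylbut-1-enyl]phenyl}-2,2-dimethoxy-2-[4-(3-methylbut-2-enyloxy)phenyl]ethanone
Conditions: H2 (1 atm), Pd/CaCO3 poisoned with Pb(OAc)2, quinoline, EtOAc, 20 °C, stopped after 1 equiv H2
Reagents that add atoms: none
Why: Lindlar semihydrogenation; syn delivery of hydrogen on the poisoned surface gives the Z alkene, and the trisubstituted prenyl alkene, the hindered ketone and the C–F bonds should not be reduced.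

Step 7
Reactants: 12 1-{2,4,6-trifluoro-3-[(Z)-3-hydroxy-3-methylbut-1-enyl]phenyl}-2,2-dimethoxy-2-[4-(3-methylbut-2-enyloxy)phenyl]ethanone
Product: 14 1-(5,7-difluoro-2,2-dimethyl-2H-chromen-6-yl)-2,2-dimethoxy-2-[4-(3-methylbut-2-enyloxy)phenyl]ethanone, via Meisenheimer adduct 13 (not isolated)
Conditions: Cs2CO3 (2 equiv), DMF (0.02 M), 60 °C
Reagents that add atoms: none
Why: Cs2CO3 deprotonates a small equilibrium share of the tertiary allylic alcohol, and the cis alkene holds the alkoxide over the two fluorine-bearing carbons that flank the side chain. Addition at the one para to the ketone gives the cyclohexadienyl anion 13, whose charge runs through C6 onto the ketone oxygen and is further stabilised inductively by the two fluorines meta to the point of attack; loss of fluoride then restores the arene (addition–elimination, SNAr). The closest known reaction type is the intramolecular SNAr etherification of carbonyl-activated fluoroarenes by a tethered alkoxide. The pyran ring (O1, C2, C3, C4, C4a, C8a) closes by attack of oxygen on an aromatic sp2 carbon, formally 6-exo-trig if C8a=C8 is taken as the accepting bond, and the cis tether lets the oxygen approach perpendicular to the ring plane. No stereocentre is formed. The step needs para- over ortho-fluoride displacement (linear over angular fusion): the large, weakly coordinating caesium ion in DMF gives a loose ion pair that is not guided to the ketone oxygen, and the ortho carbon is shielded on both sides by the side-chain carbon and by the twisted ketone with its quaternary ketal carbon, while the para carbon has a hydrogen neighbour. The fluorine at the other ortho position cannot be reached by the tether, the ketal at Cb rules out enolisation, and moderate dilution and temperature keep intermolecular substitution and attack by dimethylamine from the solvent in check.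

Step 8
Reactants: 14 1-(5,7-difluoro-2,2-dimethyl-2H-chromen-6-yl)-2,2-dimethoxy-2-[4-(3-methylbut-2-enyloxy)phenyl]ethanone
Product: 15 1-{5-fluoro-2,2-dimethyl-7-[2-(trimethylsilyl)ethoxy]-2H-chromen-6-yl}-2,2-dimethoxy-2-[4-(3-methylbut-2-enyloxy)phenyl]ethanone
Conditions: Me3SiCH2CH2OH (1.05 equiv), NaH (1.05 equiv), THF, 0 °C; then 14, −20 → 0 °C
Reagents that add atoms: 2-(trimethylsilyl)ethanol, C[Si](C)(C)CCO
Why: Intermolecular SNAr of a fluoride ortho to the ketone by a sodium alkoxide; the two fluorides are electronically equivalent, so the choice should fall on C7, which has a hydrogen neighbour, whereas C5 lies between C4a and the acyl carbon. The new ether is meta to C5 and donates into the ketone, so a second substitution should be slower and one equivalent of alkoxide should stop at 15.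

Step 9
Reactants: 15 1-{5-fluoro-2,2-dimethyl-7-[2-(trimethylsilyl)ethoxy]-2H-chromen-6-yl}-2,2-dimethoxy-2-[4-(3-methylbut-2-enyloxy)phenyl]ethanone
Product: 16 1-{5-methoxy-2,2-dimethyl-7-[2-(trimethylsilyl)ethoxy]-2H-chromen-6-yl}-2,2-dimethoxy-2-[4-(3-methylbut-2-enyloxy)phenyl]ethanone
Conditions: NaOMe (3 equiv), DMF, 50 °C
Reagents that add atoms: sodium methoxide, C[O-].[Na+]
Why: SNAr of the last fluoride, which is ortho to the ketone and meta to both ring ethers, so the ethers do not deactivate it by resonance; methoxide is small enough for the flanked C5 position.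

Step 10
Reactants: 16 1-{5-methoxy-2,2-dimethyl-7-[2-(trimethylsilyl)ethoxy]-2H-chromen-6-yl}-2,2-dimethoxy-2-[4-(3-methylbut-2-enyloxy)phenyl]ethanone
Product: 17 1-(7-hydroxy-5-methoxy-2,2-dimethyl-2H-chromen-6-yl)-2,2-dimethoxy-2-[4-(3-methylbut-2-enyloxy)phenyl]ethanone
Conditions: Bu4NF (3 equiv), THF, 60 °C; aq. NH4Cl
Reagents that add atoms: none
Why: Fluoride attacks silicon and the 2-silylethyl ether fragments to ethylene and the phenoxide, a good leaving group because it is ortho to the ketone (fluoride-induced beta-elimination); the ketal, the prenyl ether and both alkenes are inert to fluoride.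

Step 11
Reactants: 17 1-(7-hydroxy-5-methoxy-2,2-dimethyl-2H-chromen-6-yl)-2,2-dimethoxy-2-[4-(3-methylbut-2-enyloxy)phenyl]ethanone
Product: 18 Ficucaricone C, 1-(7-hydroxy-5-methoxy-2,2-dimethyl-2H-chromen-6-yl)-2-[4-(3-methylbut-2-enyloxy)phenyl]ethane-1,2-dione
Conditions: 1 M aq. HCl–THF (1:3), 20 °C, dark
Reagents that add atoms: water, O
Why: Acid-catalysed ketal hydrolysis; the oxocarbenium ion at Cb is stabilised by the para-alkoxyphenyl ring, so dilute aqueous acid at room temperature should suffice. Protonation of the aryl ether oxygen or of the prenyl alkene, which would be needed to lose the prenyl group, should be much slower under these conditions.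

## Compound list

1 | methyl 2-(4-hydroxyphenyl)-2-oxoacetate | COC(=O)C(=O)c1ccc(O)cc1 | starting material
2 | methyl 2-(4-hydroxyphenyl)-2,2-dimethoxyacetate | COC(=O)C(OC)(OC)c1ccc(O)cc1 | intermediate
3 | prenyl bromide (1-bromo-3-methylbut-2-ene) | CC(C)=CCBr | starting material
4 | methyl 2,2-dimethoxy-2-[4-(3-methylbut-2-enyloxy)phenyl]acetate | COC(=O)C(OC)(OC)c1ccc(OCC=C(C)C)cc1 | intermediate
5 | N,2,2-trimethoxy-N-methyl-2-[4-(3-methylbut-2-enyloxy)phenyl]acetamide | CON(C)C(=O)C(OC)(OC)c1ccc(OCC=C(C)C)cc1 | intermediate
6 | 1,3,5-trifluoro-2-iodobenzene | Fc1cc(F)c(I)c(F)c1 | starting material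
7 | 2-methylbut-3-yn-2-ol | CC(C)(O)C#C | starting material
8 | 2-methyl-4-(2,4,6-trifluorophenyl)but-3-yn-2-ol | CC(C)(O)C#Cc1c(F)cc(F)cc1F | intermediate
9 | lithium 2-methyl-4-(2,4,6-trifluoro-3-lithiophenyl)but-3-yn-2-olate (dilithiated alkynol, not isolated) | [Li]OC(C)(C)C#Cc1c(F)cc(F)c([Li])c1F | intermediate
10 | dilithium salt of the tetrahedral adduct of 9 at the amide carbonyl of 5 (not isolated) | [Li]OC(C)(C)C#Cc1c(F)cc(F)c(C(O[Li])(N(C)OC)C(OC)(OC)c2ccc(OCC=C(C)C)cc2)c1F | intermediate
11 | 1-[2,4,6-trifluoro-3-(3-hydroxy-3-methylbut-1-ynyl)phenyl]-2,2-dimethoxy-2-[4-(3-methylbut-2-enyloxy)phenyl]ethanone | CC(C)(O)C#Cc1c(F)cc(F)c(C(=O)C(OC)(OC)c2ccc(OCC=C(C)C)cc2)c1F | intermediate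
12 | 1-{2,4,6-trifluoro-3-[(Z)-3-hydroxy-3-methylbut-1-enyl]phenyl}-2,2-dimethoxy-2-[4-(3-methylbut-2-enyloxy)phenyl]ethanone | CC(C)(O)/C=C\c1c(F)cc(F)c(C(=O)C(OC)(OC)c2ccc(OCC=C(C)C)cc2)c1F | intermediate
13 | caesium enolate form of the Meisenheimer adduct, with sp3 C8a carrying F and O1 (racemic, not isolated) | [Cs+].[O-]C(=C1C(F)=CC2(F)OC(C)(C)C=CC2=C1F)C(OC)(OC)c1ccc(OCC=C(C)C)cc1 | intermediate
14 | 1-(5,7-difluoro-2,2-dimethyl-2H-chromen-6-yl)-2,2-dimethoxy-2-[4-(3-methylbut-2-enyloxy)phenyl]ethanone | Fc1c2c(cc(F)c1C(=O)C(OC)(OC)c1ccc(OCC=C(C)C)cc1)OC(C)(C)C=C2 | intermediate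
15 | 1-{5-fluoro-2,2-dimethyl-7-[2-(trimethylsilyl)ethoxy]-2H-chromen-6-yl}-2,2-dimethoxy-2-[4-(3-methylbut-2-enyloxy)phenyl]ethanone | Fc1c2c(cc(OCC[Si](C)(C)C)c1C(=O)C(OC)(OC)c1ccc(OCC=C(C)C)cc1)OC(C)(C)C=C2 | intermediate
16 | 1-{5-methoxy-2,2-dimethyl-7-[2-(trimethylsilyl)ethoxy]-2H-chromen-6-yl}-2,2-dimethoxy-2-[4-(3-methylbut-2-enyloxy)phenyl]ethanone | COc1c2c(cc(OCC[Si](C)(C)C)c1C(=O)C(OC)(OC)c1ccc(OCC=C(C)C)cc1)OC(C)(C)C=C2 | intermediate
17 | 1-(7-hydroxy-5-methoxy-2,2-dimethyl-2H-chromen-6-yl)-2,2-dimethoxy-2-[4-(3-methylbut-2-enyloxy)phenyl]ethanone | COc1c2c(cc(O)c1C(=O)C(OC)(OC)c1ccc(OCC=C(C)C)cc1)OC(C)(C)C=C2 | intermediate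
18 | Ficucaricone C, 1-(7-hydroxy-5-methoxy-2,2-dimethyl-2H-chromen-6-yl)-2-[4-(3-methylbut-2-enyloxy)phenyl]ethane-1,2-dione | COc1c2c(cc(O)c1C(=O)C(=O)c1ccc(OCC=C(C)C)cc1)OC(C)(C)C=C2 | target

## Step count and least certain steps

Total step count: 11. Longest linear sequence: 10 steps (1 → 2 → 4 → 5 → 11 → 12 → 14 → 15 → 16 → 17 → 18).

**Step 7 (key step).** The most likely failure is closure at the fluorine-bearing carbon ortho to the ketone, which gives the angular fusion. The ketone is twisted out of the ring plane by its two ortho fluorines, so it activates the para position less than a coplanar ketone would, and the steric shielding of the ortho carbon may not make up for that. Slow closure would also let intermolecular substitution compete.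

Fallback: close the pyran before the ketone is present, so that the two candidate fluorines are equivalent. Alkynol 8 is semihydrogenated over Pd/CaCO3 poisoned with Pb(OAc)2 to (Z)-2-methyl-4-(2,4,6-trifluorophenyl)but-3-en-2-ol F1. NaH in DMF at 60–80 °C closes the ring by intramolecular SNAr on the trifluoroarene to give 5,7-difluoro-2,2-dimethyl-2H-chromene F2. LiN(i-Pr)2 at −78 °C then removes the C6 hydrogen, the only one between two fluorines, and acylation with 5 returns to the route at 14. The price is a ring closure without carbonyl activation and a lithiation that must prefer C6 over C8.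

**Step 8.** The two ortho fluorides differ only in steric environment, so discrimination may be incomplete, with substitution at C5 or at both positions. Addition of the alkoxide to the ketone followed by C–C cleavage is a second possibility.

Fallback: place the C7 oxygen on the template before the ring is assembled.
- Commercial 1,3,5-trifluorobenzene F3 and sodium 2-(trimethylsilyl)ethoxide give [2-(3,5-difluorophenoxy)ethyl]trimethylsilane F4.
- n-BuLi at −78 °C lithiates between the two fluorines, and iodine gives [2-(3,5-difluoro-4-iodophenoxy)ethyl]trimethylsilane F5.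
- Sonogashira coupling with 7 gives 4-{2,6-difluoro-4-[2-(trimethylsilyl)ethoxy]phenyl}-2-methylbut-3-yn-2-ol F6.
- s-BuLi (2 equiv) removes one of the two equivalent hydrogens between fluorine and the ether, and 5 gives 1-{2,4-difluoro-3-(3-hydroxy-3-methylbut-1-ynyl)-6-[2-(trimethylsilyl)ethoxy]phenyl}-2,2-dimethoxy-2-[4-(3-methylbut-2-enyloxy)phenyl]ethanone F7.
- Semihydrogenation gives 1-{2,4-difluoro-3-[(Z)-3-hydroxy-3-methylbut-1-enyl]-6-[2-(trimethylsilyl)ethoxy]phenyl}-2,2-dimethoxy-2-[4-(3-methylbut-2-enyloxy)phenyl]ethanone F8.
- Cs2CO3 in DMF closes the pyran at the fluoride para to the ketone and returns to the route at 15.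

**Step 9.** Displacement at the flanked C5–F on a ring that is now richer in electrons may be slow. At the temperature it needs, methoxide may add to the ketone (C–C cleavage) or attack silicon, and loss of the silylethyl group would leave a phenoxide that stops the substitution.

Fallback: from 15, introduce the oxygen with an alpha-effect nucleophile and methylate afterwards. Acetohydroxamic acid and K2CO3 in DMSO at 80 °C should give 1-{5-hydroxy-2,2-dimethyl-7-[2-(trimethylsilyl)ethoxy]-2H-chromen-6-yl}-2,2-dimethoxy-2-[4-(3-methylbut-2-enyloxy)phenyl]ethanone F9. MeI and K2CO3 in DMF then methylate the only free phenol and return to the route at 16.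

**Step 5.** The stabilised, doubly ortho-substituted aryllithium may add only slowly to the hindered amide at the low temperature it requires. On warming it would lose LiF and form an aryne.

Fallback: use a more electrophilic partner and oxidise afterwards. Amide 5 is reduced with i-Bu2AlH at −78 °C to 2,2-dimethoxy-2-[4-(3-methylbut-2-enyloxy)phenyl]acetaldehyde F10. Aryllithium 9, made from 8 as before, adds at −78 °C to give racemic 1-[2,4,6-trifluoro-3-(3-hydroxy-3-methylbut-1-ynyl)phenyl]-2,2-dimethoxy-2-[4-(3-methylbut-2-enyloxy)phenyl]ethanol F11. Dess–Martin periodinane oxidises the secondary alcohol and returns to the route at 11.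

**Step 11.** The ketal is slowed by the adjacent carbonyl. Before it opens, the prenyl group may be lost by ionisation of the allyl aryl ether, or the chromene double bond may be hydrated.

Fallback: accept loss of the prenyl group and put it back selectively. From 17, stronger aqueous acid (3 M HCl–THF, 40 °C) should give 1-(7-hydroxy-5-methoxy-2,2-dimethyl-2H-chromen-6-yl)-2-(4-hydroxyphenyl)ethane-1,2-dione F12. Prenyl bromide 3 with K2CO3 (1 equiv) in acetone should then alkylate the unhindered ring-B phenol and not the chelated, flanked C7 hydroxyl, returning to the route at 18.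

## Further compounds

F1 | step 7 | (Z)-2-methyl-4-(2,4,6-trifluorophenyl)but-3-en-2-ol | CC(C)(O)/C=C\c1c(F)cc(F)cc1F
F2 | step 7 | 5,7-difluoro-2,2-dimethyl-2H-chromene | CC1(C)C=Cc2c(F)cc(F)cc2O1
F3 | step 8 | 1,3,5-trifluorobenzene | Fc1cc(F)cc(F)c1
F4 | step 8 | [2-(3,5-difluorophenoxy)ethyl]trimethylsilane | C[Si](C)(C)CCOc1cc(F)cc(F)c1
F5 | step 8 | [2-(3,5-difluoro-4-iodophenoxy)ethyl]trimethylsilane | C[Si](C)(C)CCOc1cc(F)c(I)c(F)c1
F6 | step 8 | 4-{2,6-difluoro-4-[2-(trimethylsilyl)ethoxy]phenyl}-2-methylbut-3-yn-2-ol | CC(C)(O)C#Cc1c(F)cc(OCC[Si](C)(C)C)cc1F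
F7 | step 8 | 1-{2,4-difluoro-3-(3-hydroxy-3-methylbut-1-ynyl)-6-[2-(trimethylsilyl)ethoxy]phenyl}-2,2-dimethoxy-2-[4-(3-methylbut-2-enyloxy)phenyl]ethanone | CC(C)(O)C#Cc1c(F)cc(OCC[Si](C)(C)C)c(C(=O)C(OC)(OC)c2ccc(OCC=C(C)C)cc2)c1F
F8 | step 8 | 1-{2,4-difluoro-3-[(Z)-3-hydroxy-3-methylbut-1-enyl]-6-[2-(trimethylsilyl)ethoxy]phenyl}-2,2-dimethoxy-2-[4-(3-methylbut-2-enyloxy)phenyl]ethanone | CC(C)(O)/C=C\c1c(F)cc(OCC[Si](C)(C)C)c(C(=O)C(OC)(OC)c2ccc(OCC=C(C)C)cc2)c1F
F9 | step 9 | 1-{5-hydroxy-2,2-dimethyl-7-[2-(trimethylsilyl)ethoxy]-2H-chromen-6-yl}-2,2-dimethoxy-2-[4-(3-methylbut-2-enyloxy)phenyl]ethanone | Oc1c2c(cc(OCC[Si](C)(C)C)c1C(=O)C(OC)(OC)c1ccc(OCC=C(C)C)cc1)OC(C)(C)C=C2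
F10 | step 5 | 2,2-dimethoxy-2-[4-(3-methylbut-2-enyloxy)phenyl]acetaldehyde | O=CC(OC)(OC)c1ccc(OCC=C(C)C)cc1
F11 | step 5 | 1-[2,4,6-trifluoro-3-(3-hydroxy-3-methylbut-1-ynyl)phenyl]-2,2-dimethoxy-2-[4-(3-methylbut-2-enyloxy)phenyl]ethanol (racemic) | CC(C)(O)C#Cc1c(F)cc(F)c(C(O)C(OC)(OC)c2ccc(OCC=C(C)C)cc2)c1F
F12 | step 11 | 1-(7-hydroxy-5-methoxy-2,2-dimethyl-2H-chromen-6-yl)-2-(4-hydroxyphenyl)ethane-1,2-dione | COc1c2c(cc(O)c1C(=O)C(=O)c1ccc(O)cc1)OC(C)(C)C=C2
A1 | alternative 1 | 7-O-methoxymethyl ficucaricone C | COc1c2c(cc(OCOC)c1C(=O)C(=O)c1ccc(OCC=C(C)C)cc1)OC(C)(C)C=C2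
A2 | alternative 1 | 1,4-dimethylpiperazine-2,3-dione | CN1CCN(C)C(=O)C1=O
A3 | alternative 1 | 4-(3-methylbut-2-enyloxy)phenyllithium | [Li]c1ccc(OCC=C(C)C)cc1
A4 | alternative 1 | 6-lithio-5-methoxy-7-(methoxymethoxy)-2,2-dimethyl-2H-chromene | COc1c2c(cc(OCOC)c1[Li])OC(C)(C)C=C2
A5 | alternative 2 | 3-(4-hydroxyphenyl)-5-methoxy-8,8-dimethyl-7,8-dihydro-6H-pyrano[3,2-g]chromen-4-one | COc1c2c(cc3occ(-c4ccc(O)cc4)c(=O)c13)OC(C)(C)CC2
A6 | alternative 3 | 7-hydroxy-5-methoxy-2,2-dimethyl-2H-chromene-6-carbaldehyde | COc1c2c(cc(O)c1C=O)OC(C)(C)C=C2
A7 | alternative 3 | 4,6-dihydroxy-2-methoxybenzene-1,3-dicarbaldehyde | COc1c(C=O)c(O)cc(O)c1C=O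
A8 | alternative 3 | (2-methylprop-1-enyl)boronic acid | CC(C)=CB(O)O
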